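The tetrahydrofuran ring (O1, C2 to C5; C2 carries the 4-hydroxy-3,5-dimethoxyphenyl ring, C3 the feruloyloxymethyl group, C4 the 4-hydroxy-3-methoxybenzyl group) is closed at the O1–C2 bond. C2 is benzylic to a para-oxygenated ring, so a carbinol there ionises under mild acid to a quinone-methide-type cation, and only the hydroxyl on C5 can reach it in a five-membered closure. In one operation this closes the ring, sets C2 trans to C3 from both carbinol epimers and leaves the C3 hydroxymethyl free for the ferulate. The precursor is an open-chain (2R,3R)-triol, assembled by a tandem conjugate addition–aldol reaction on a menthol-derived butenolide.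

Key step: step 5

Remark: the carbinol carbon made in step 2 is carried as a mixture of epimers (written without a descriptor) because step 5 erases and resets it; compounds 1, 2, 4, 5 and 14 are taken as catalogue chemicals.

Step 1
Reactants: 1 4-(benzyloxy)-3-methoxybenzaldehyde; 2 propane-1,3-dithiol
Product: 3 2-[4-(benzyloxy)-3-methoxyphenyl]-1,3-dithiane
Conditions: BF3·OEt2 (0.1 equiv), CH2Cl2, 0 °C to rt
Reagents that add atoms: none
Why: Lewis-acid-catalysed dithioacetalisation of an aryl aldehyde turns the aldehyde carbon into a benzyl-anion equivalent, and the benzyl ether is inert to catalytic BF3·OEt2.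

Step 2
Reactants: 3 2-[4-(benzyloxy)-3-methoxyphenyl]-1,3-dithiane; 4 (5R)-5-(l-menthyloxy)furan-2(5H)-one; 5 4-(benzyloxy)-3,5-dimethoxybenzaldehyde
Product: 8 (3S,4R,5R)-3-{[4-(benzyloxy)-3,5-dimethoxyphenyl](hydroxy)methyl}-4-{2-[4-(benzyloxy)-3-methoxyphenyl]-1,3-dithian-2-yl}-5-(l-menthyloxy)dihydrofuran-2(3H)-one (mixture of carbinol epimers), via 2-lithio-1,3-dithiane 6 (not isolated), via lactone lithium enolate 7 (not isolated)
Conditions: n-BuLi (1.0 equiv), THF, −78 to −20 °C; then 4, −78 °C; then 5, −78 °C; AcOH quench at −78 °C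
Reagents that add atoms: none
Why: Tandem Michael addition–aldol reaction, in which the soft sulfur-stabilised anion 6 adds 1,4 to the butenolide on the face anti to the C5 menthyloxy group (sets C4 as R) and enolate 7 takes up the aldehyde anti to the new dithianyl group (sets C3 as S, 3,4-trans).

Step 3
Reactants: 8 tandem adduct
Product: 9 (3S,4R,5R)-4-[4-(benzyloxy)-3-methoxybenzyl]-3-{[4-(benzyloxy)-3,5-dimethoxyphenyl](hydroxy)methyl}-5-(l-menthyloxy)dihydrofuran-2(3H)-one
Conditions: NiCl2·6H2O, NaBH4, MeOH/THF, 0 °C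
Reagents that add atoms: none
Why: Hydrogenolytic desulfurisation of the benzylic dithioketal with Ni2B made in the flask should turn the dithiane carbon into the benzyl CH2 without cleaving the aryl benzyl ethers, the benzylic hydroxyl or the acetal, and no stereocentre is touched.

Step 4
Reactants: 9 desulfurised lactone
Product: 10 (2R,3R)-2-{[4-(benzyloxy)-3,5-dimethoxyphenyl](hydroxy)methyl}-3-[4-(benzyloxy)-3-methoxybenzyl]butane-1,4-diol
Conditions: LiAlH4, THF, 0 °C to rt; aqueous NaOH work-up
Reagents that add atoms: none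
Why: Hydride reduction of the lactone and of the acetal carbon it unmasks as an aldehyde gives both primary alcohols and releases menthol, while C3 and C4 of the lactone are carried over unchanged as C2 and C3 of the butanediol.

Step 5
Reactants: 10 triol (both carbinol epimers)
Product: 12 {(2S,3R,4R)-2-[4-(benzyloxy)-3,5-dimethoxyphenyl]-4-[4-(benzyloxy)-3-methoxybenzyl]tetrahydrofuran-3-yl}methanol, via benzylic cation 11 (not isolated)
Conditions: (+)-10-camphorsulfonic acid (0.1 equiv), CH2Cl2, 0 °C to rt; Et3N quench as soon as 10 is consumed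
Reagents that add atoms: none
Why: The acid protonates the benzylic hydroxyl of either epimer of 10, water leaves, and cation 11, stabilised as an oxocarbenium by the para-benzyloxy group (a quinone-methide-type cation), is captured by the C4 hydroxyl of the butanediol to form the O1–C2 bond. The closest known reaction type is the acid-catalysed SN1 cycloetherification of a 1,4-diol carrying an electron-rich benzylic carbinol, the usual closure of 2-aryltetrahydrofuran lignans. The one ring closed is the tetrahydrofuran, in a 5-exo-trig mode at the trigonal cationic carbon. The new stereocentre C2 (S) is controlled by the adjacent C3 stereocentre: the aryl group takes the face trans to the C3 hydroxymethyl group, and because ionisation is reversible the trans isomer is also the one that should accumulate, so both carbinol epimers converge. The step needs site selectivity among the hydroxyls and oxygen over carbon capture: the C3 hydroxymethyl could only close an oxetane and the primary–primary diol closure needs forcing acid, while Friedel–Crafts attack by the benzyl ring (to a six-membered aryltetralin) is slower than oxygen capture with a weak acid at 0 °C and short contact time.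

Step 6
Reactants: 12 dibenzyl tetrahydrofuran alcohol
Product: 13 [(2S,3R,4R)-2-(4-hydroxy-3,5-dimethoxyphenyl)-4-(4-hydroxy-3-methoxybenzyl)tetrahydrofuran-3-yl]methanol
Conditions: H2 (1 atm), 10% Pd/C, EtOAc, rt, stopped after uptake for two benzyl groups
Reagents that add atoms: none
Why: Catalytic hydrogenolysis cleaves the two aryl benzyl ethers faster than the benzylic C2–O1 bond of the 2-aryltetrahydrofuran in a neutral, non-protic solvent, so the ring and all three stereocentres should survive.

Step 7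
Reactants: 13 phenolic tetrahydrofuran alcohol; 14 (E)-ferulic acid
Product: 15 [(2S,3R,4R)-2-(4-hydroxy-3,5-dimethoxyphenyl)-4-(4-hydroxy-3-methoxybenzyl)tetrahydrofuran-3-yl]methyl (E)-3-(4-hydroxy-3-methoxyphenyl)prop-2-enoate
Conditions: PPh3 (1.3 equiv), DIAD (1.3 equiv), 14 (1.2 equiv), THF, 0 °C to rt
Reagents that add atoms: none
Why: Mitsunobu esterification activates the only aliphatic hydroxyl and displaces it with the ferulate carboxylate, which is far more acidic than the three phenols and therefore the preferred nucleophile, so no phenol protection is needed and the E-alkene and the ring stereocentres are untouched.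

Compound list
1 | 4-(benzyloxy)-3-methoxybenzaldehyde | O=Cc1ccc(OCc2ccccc2)c(OC)c1 | starting material
2 | propane-1,3-dithiol | SCCCS | starting material
3 | 2-[4-(benzyloxy)-3-methoxyphenyl]-1,3-dithiane | COc1cc(C2SCCCS2)ccc1OCc1ccccc1 | intermediate
4 | (5R)-5-{[(1R,2S,5R)-2-isopropyl-5-methylcyclohexyl]oxy}furan-2(5H)-one | CC(C)[C@@H]1CC[C@@H](C)C[C@H]1O[C@@H]2OC(=O)C=C2 | starting material
5 | 4-(benzyloxy)-3,5-dimethoxybenzaldehyde | COc1cc(C=O)cc(OC)c1OCc1ccccc1 | starting material
6 | 2-lithio-2-[4-(benzyloxy)-3-methoxyphenyl]-1,3-dithiane | [Li]C1(SCCCS1)c1ccc(OCc2ccccc2)c(OC)c1 | intermediate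
7 | lithium enolate of the conjugate adduct (C2–OLi, C2=C3; C4 and C5 configured as in 8) | CC(C)[C@@H]1CC[C@@H](C)C[C@H]1O[C@@H]2OC(O[Li])=C[C@H]2C3(SCCCS3)c4ccc(OCc5ccccc5)c(OC)c4 | intermediate
8 | (3S,4R,5R)-3-{[4-(benzyloxy)-3,5-dimethoxyphenyl](hydroxy)methyl}-4-{2-[4-(benzyloxy)-3-methoxyphenyl]-1,3-dithian-2-yl}-5-(l-menthyloxy)dihydrofuran-2(3H)-one, carbinol epimers | CC(C)[C@@H]1CC[C@@H](C)C[C@H]1O[C@@H]2OC(=O)[C@H](C(O)c3cc(OC)c(OCc4ccccc4)c(OC)c3)[C@H]2C5(SCCCS5)c6ccc(OCc7ccccc7)c(OC)c6 | intermediate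
9 | (3S,4R,5R)-4-[4-(benzyloxy)-3-methoxybenzyl]-3-{[4-(benzyloxy)-3,5-dimethoxyphenyl](hydroxy)methyl}-5-(l-menthyloxy)dihydrofuran-2(3H)-one, carbinol epimers | CC(C)[C@@H]1CC[C@@H](C)C[C@H]1O[C@@H]2OC(=O)[C@H](C(O)c3cc(OC)c(OCc4ccccc4)c(OC)c3)[C@H]2Cc5ccc(OCc6ccccc6)c(OC)c5 | intermediate
10 | (2R,3R)-2-{[4-(benzyloxy)-3,5-dimethoxyphenyl](hydroxy)methyl}-3-[4-(benzyloxy)-3-methoxybenzyl]butane-1,4-diol, carbinol epimers | OC[C@H](C(O)c1cc(OC)c(OCc2ccccc2)c(OC)c1)[C@@H](Cc1ccc(OCc2ccccc2)c(OC)c1)CO | intermediate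
11 | benzylic cation formed from 10 by loss of the carbinol hydroxyl | OC[C@H]([CH+]c1cc(OC)c(OCc2ccccc2)c(OC)c1)[C@@H](Cc1ccc(OCc2ccccc2)c(OC)c1)CO | intermediate
12 | {(2S,3R,4R)-2-[4-(benzyloxy)-3,5-dimethoxyphenyl]-4-[4-(benzyloxy)-3-methoxybenzyl]tetrahydrofuran-3-yl}methanol | OC[C@H]1[C@@H](Cc2ccc(OCc3ccccc3)c(OC)c2)CO[C@@H]1c4cc(OC)c(OCc5ccccc5)c(OC)c4 | intermediate
13 | [(2S,3R,4R)-2-(4-hydroxy-3,5-dimethoxyphenyl)-4-(4-hydroxy-3-methoxybenzyl)tetrahydrofuran-3-yl]methanol | OC[C@H]1[C@@H](Cc2ccc(O)c(OC)c2)CO[C@@H]1c3cc(OC)c(O)c(OC)c3 | intermediate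
14 | (E)-3-(4-hydroxy-3-methoxyphenyl)prop-2-enoic acid (ferulic acid) | COc1cc(/C=C/C(=O)O)ccc1O | starting material
15 | [(2S,3R,4R)-2-(4-hydroxy-3,5-dimethoxyphenyl)-4-(4-hydroxy-3-methoxybenzyl)tetrahydrofuran-3-yl]methyl (E)-3-(4-hydroxy-3-methoxyphenyl)prop-2-enoate | COc1cc(/C=C/C(=O)OC[C@H]2[C@@H](Cc3ccc(O)c(OC)c3)CO[C@@H]2c2cc(OC)c(O)c(OC)c2)ccc1O | target

Total step count: 7. Longest linear sequence: 7 steps (1 → 3 → 8 → 9 → 10 → 12 → 13 → 15).

Steps most likely to fail

Step 5. The cation may be diverted into Friedel–Crafts closure onto the electron-rich benzyl ring, or repeated acid-mediated ring opening may erode the trans selectivity. The fallback sets out from 10 and comes back at 13, so step 6 is not needed. Brief hydrogenolysis of 10 (H2, 10% Pd/C, EtOAc, rt) should give the free-phenol triol F1. TMSBr in CH2Cl2 at 0 °C should convert only its para-hydroxybenzylic hydroxyl into the benzylic bromide F2. Shaking with saturated aqueous NaHCO3 should eliminate HBr to the para-quinone methide F3. Under these neutral conditions the benzyl ring cannot compete, and the C5-side hydroxyl should add by intramolecular oxa-1,6-addition to give 13.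

Step 2. The enolate may fail to capture the aldehyde next to the bulky dithianyl group, or the aldolate may revert on quench. The fallback sets out from 3 and 4 and comes back at 9, so step 3 is absorbed. Lithiated 3 is added to 4 as before, but the enolate is protonated (AcOH, −78 °C) to give the conjugate adduct F4. Desulfurisation with NiCl2·6H2O and NaBH4 should give the 4-benzyl lactone F5. Deprotonation with LiN(iPr)2 in THF at −78 °C and addition of 5 should then give 9 by an aldol reaction of the unhindered enolate anti to the C4 benzyl group.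

Step 7. Phenol alkylation or sluggish activation of the β-branched primary alcohol may compete with ester formation. The fallback sets out from 13 and comes back at 15. Selective acetylation of the two phenols (Ac2O, aqueous NaOH, THF, 0 °C; only the phenoxides react) should give the diacetate F6. Steglich esterification with commercial (E)-4-acetoxy-3-methoxycinnamic acid (EDC·HCl, DMAP, CH2Cl2) should give the triacetate F7. Pyrrolidine in EtOAc at rt should remove the three aryl acetates and leave the alkyl cinnamate, giving 15.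

Further compounds
F1 | step 5 | (2R,3R)-2-[hydroxy(4-hydroxy-3,5-dimethoxyphenyl)methyl]-3-(4-hydroxy-3-methoxybenzyl)butane-1,4-diol, carbinol epimers | OC[C@H](C(O)c1cc(OC)c(O)c(OC)c1)[C@@H](Cc1ccc(O)c(OC)c1)CO
F2 | step 5 | (2R,3R)-2-[bromo(4-hydroxy-3,5-dimethoxyphenyl)methyl]-3-(4-hydroxy-3-methoxybenzyl)butane-1,4-diol, bromide epimers | OC[C@H](C(Br)c1cc(OC)c(O)c(OC)c1)[C@@H](Cc1ccc(O)c(OC)c1)CO
F3 | step 5 | 4-[(2R,3R)-4-hydroxy-2-(hydroxymethyl)-3-(4-hydroxy-3-methoxybenzyl)butylidene]-2,6-dimethoxycyclohexa-2,5-dien-1-one | OC[C@H](C=C1C=C(OC)C(=O)C(OC)=C1)[C@@H](Cc1ccc(O)c(OC)c1)CO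
F4 | step 2 | (4R,5R)-4-{2-[4-(benzyloxy)-3-methoxyphenyl]-1,3-dithian-2-yl}-5-(l-menthyloxy)dihydrofuran-2(3H)-one | CC(C)[C@@H]1CC[C@@H](C)C[C@H]1O[C@@H]2OC(=O)C[C@H]2C3(SCCCS3)c4ccc(OCc5ccccc5)c(OC)c4
F5 | step 2 | (4R,5R)-4-[4-(benzyloxy)-3-methoxybenzyl]-5-(l-menthyloxy)dihydrofuran-2(3H)-one | CC(C)[C@@H]1CC[C@@H](C)C[C@H]1O[C@@H]2OC(=O)C[C@H]2Cc3ccc(OCc4ccccc4)c(OC)c3
F6 | step 7 | [(2S,3R,4R)-2-(4-acetoxy-3,5-dimethoxyphenyl)-4-(4-acetoxy-3-methoxybenzyl)tetrahydrofuran-3-yl]methanol | OC[C@H]1[C@@H](Cc2ccc(OC(C)=O)c(OC)c2)CO[C@@H]1c3cc(OC)c(OC(C)=O)c(OC)c3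
F7 | step 7 | [(2S,3R,4R)-2-(4-acetoxy-3,5-dimethoxyphenyl)-4-(4-acetoxy-3-methoxybenzyl)tetrahydrofuran-3-yl]methyl (E)-3-(4-acetoxy-3-methoxyphenyl)prop-2-enoate | COc1cc(/C=C/C(=O)OC[C@H]2[C@@H](Cc3ccc(OC(C)=O)c(OC)c3)CO[C@@H]2c4cc(OC)c(OC(C)=O)c(OC)c4)ccc1OC(C)=O
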